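Everything rests on cutting ring A at C4a–C5. Ring A (C4a, C5, C6, C7, C8, C8a) carries oxygen and methyl alternately, the pattern of a propionate-extended polyketide, so it is made in one operation in step 8: magnesium methoxide lets C4a, the α-carbon of the vinylogous ester O1–C8a=C4a–C4=O of a (2S)-2-aryl-2,3-dihydropyran-4-one, be acylated by the ester carbon C5 of the side chain on C8a, and enolisation aromatises the new ring. The precursor 15 already holds C2 and bears CH(Me)–CO–CH(Me)–CO2Me at C8a; it is built from an aldol-derived β-silyloxy ester and a diketo ester trianion and closed by cyclodehydration, so no strong base ever meets ring C.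

Key step: step 8

Remark (assumption): the (S,S)-bisphosphoramide of step 3 is taken to direct the ketene acetal to the Si face of aldehyde 4, recalled from its additions to aryl aldehydes and not verified here; the configuration of 7 is to be checked by MTPA ester analysis and the (R,R)-catalyst used if the sense is opposite.

Step 1
Reactants: 1 2-methoxybenzene-1,4-diol
Product: 2 1,4-bis(benzyloxy)-2-methoxybenzene
Conditions: BnBr (2.3 equiv), K2CO3, DMF, N2, 60 °C
Reagents that add atoms: benzyl bromide, BrCc1ccccc1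
Why: Williamson ether synthesis on both phenols, run under nitrogen so that the hydroquinone is capped before air can oxidise it.

Step 2
Reactants: 2 1,4-bis(benzyloxy)-2-methoxybenzene
Product: 4 2,5-bis(benzyloxy)-4-methoxybenzaldehyde, via iminium dichlorophosphate 3 (not isolated)
Conditions: POCl3, DMF, 0 → 70 °C; then H2O
Reagents that add atoms: N,N-dimethylformamide, CN(C)C=O; water, O
Why: Vilsmeier–Haack formylation, in which the chloroiminium ion attacks C5, the only ring position that is para to one alkoxy group and ortho to another (as in 1,2,4-trialkoxybenzenes), so ring B gets all three oxygens in the right places.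

Step 3
Reactants: 4 2,5-bis(benzyloxy)-4-methoxybenzaldehyde; 5 tert-butyl[(1-methoxyethenyl)oxy]dimethylsilane
Product: 7 methyl (3S)-3-[2,5-bis(benzyloxy)-4-methoxyphenyl]-3-hydroxypropanoate, via trichlorosilyl ether 6 (not isolated)
Conditions: SiCl4 (1.5 equiv), (S,S)-bisphosphoramide derived from N,N'-dimethyl-1,1'-binaphthyl-2,2'-diamine (5 mol %), CH2Cl2, −78 °C; then aq. NaHCO3
Reagents that add atoms: none
Why: Lewis base-activated Mukaiyama aldol addition, in which the chiral phosphoramide-bound trichlorosilyl cation binds the aldehyde and should expose its Si face to the silyl ketene acetal, setting C3 (the later C2) as S, while the strongly electrophilic silicon centre should make this electron-rich, ortho-substituted aldehyde reactive enough.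

Step 4
Reactants: 7 methyl (3S)-3-[2,5-bis(benzyloxy)-4-methoxyphenyl]-3-hydroxypropanoate
Product: 8 methyl (3S)-3-[2,5-bis(benzyloxy)-4-methoxyphenyl]-3-[(tert-butyldimethylsilyl)oxy]propanoate
Conditions: TBSCl, imidazole, DMF, rt
Reagents that add atoms: tert-butyl(chloro)dimethylsilane, CC(C)(C)[Si](C)(C)Cl
Why: Imidazole-promoted silylation of the secondary alcohol, which removes the retro-aldol pathway and makes the stereocentre inert to the strong base of step 6.

Step 5
Reactants: 9 methyl 2-methyl-3-oxopentanoate; 10 N-methoxy-N-methylacetamide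
Product: 11 methyl 2,4-dimethyl-3,5-dioxohexanoate
Conditions: LiN(iPr)2 (2.2 equiv), THF, −78 → 0 °C; then 10, −78 → 0 °C; 1 M HCl
Reagents that add atoms: none
Why: γ-Acylation of a β-keto ester dianion (Claisen type), in which the second deprotonation occurs at the C4 methylene, this less stabilised carbanion attacks the Weinreb amide, and the chelated adduct prevents over-addition; the methyl ester is kept so that exchange with methoxide in step 8 is degenerate.

Step 6
Reactants: 8 methyl (3S)-3-[2,5-bis(benzyloxy)-4-methoxyphenyl]-3-[(tert-butyldimethylsilyl)oxy]propanoate; 11 methyl 2,4-dimethyl-3,5-dioxohexanoate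
Product: 12 methyl (9S)-9-[2,5-bis(benzyloxy)-4-methoxyphenyl]-9-[(tert-butyldimethylsilyl)oxy]-2,4-dimethyl-3,5,7-trioxononanoate
Conditions: 11 (2.1 equiv), LiN(iPr)2 (6.4 equiv), THF, 0 °C; then 8, −78 → −20 °C; AcOH, −78 °C
Reagents that add atoms: none
Why: Claisen acylation of a polyanion, in which LiN(iPr)2 removes the two doubly activated methine protons and then a terminal methyl proton of 11, the last-formed terminal carbanion attacks ester 8, and the second equivalent of trianion takes up the acidic proton of the new 1,3-diketone, while the silyl ether keeps the stereocentre untouched.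

Step 7
Reactants: 12 methyl (9S)-9-[2,5-bis(benzyloxy)-4-methoxyphenyl]-9-[(tert-butyldimethylsilyl)oxy]-2,4-dimethyl-3,5,7-trioxononanoate
Product: 15 methyl 4-{(2S)-2-[2,5-bis(benzyloxy)-4-methoxyphenyl]-4-oxo-3,4-dihydro-2H-pyran-6-yl}-2-methyl-3-oxopentanoate, via hydroxy trione 13 (not isolated), via cyclic hemiketal 14 (not isolated)
Conditions: HF·pyridine, pyridine, THF, 0 °C → rt; then TFA (5 mol %), CH2Cl2, 0 °C
Reagents that add atoms: none
Why: Desilylation followed by cyclodehydration of a δ-hydroxy-β-diketone to a 2,3-dihydropyran-4-one, in which the freed alcohol adds to the C5 ketone to give the six-membered hemiketal and loses water; the C–O bond at the stereocentre is never broken, so C2 stays S, and the alcohol should outcompete the enol oxygens that could close a 2-pyranone or a 4-pyranone.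

Step 8
Reactants: 15 methyl 4-{(2S)-2-[2,5-bis(benzyloxy)-4-methoxyphenyl]-4-oxo-3,4-dihydro-2H-pyran-6-yl}-2-methyl-3-oxopentanoate
Product: 16 (2S)-2-[2,5-bis(benzyloxy)-4-methoxyphenyl]-5,7-dihydroxy-6,8-dimethyl-2,3-dihydro-4H-chromen-4-one
Conditions: Mg(OMe)2 (4 equiv), MeOH/THF, 0 °C → rt; then cold 1 M HCl
Reagents that add atoms: none
Why: Mg(OMe)2 removes the acidic C6–H and C8–H; the C8 anion is a dienolate running through C8a=C4a to the C4 oxygen, and its α-carbon C4a adds to the ester carbon C5, which the magnesium chelate of the β-keto ester holds close, after which methoxide leaves (intramolecular Claisen, Dieckmann type). The closest known reaction type is the magnesium alkoxide-mediated Claisen cyclisation of 3,5,7-triketo esters and of pyranone-masked polyketides to acylphloroglucinols and 5,7-dihydroxychromones. Ring A closes through the C4a–C5 bond in a 6-(enolexo)-exo-trig mode, and enolisation of C5=O and C7=O then aromatises it irreversibly. No stereocentre is formed: C2 is carried through and the C6/C8 epimers of 15 converge. The step needs C-acylation at C4a to beat O-acylation and opening of ring C by retro-oxa-Michael elimination from a C3 enolate; O-acylation would need an eight-membered ring, and C8–H and C6–H should be far more acidic than C3–H, so a mild alkoxide at or below room temperature should not build up the C3 enolate. Once formed, the product sits as its 7-phenoxide, which should lower the acidity of C3–H further, and the cold acidic quench limits chalcone formation.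

Step 9
Reactants: 16 (2S)-2-[2,5-bis(benzyloxy)-4-methoxyphenyl]-5,7-dihydroxy-6,8-dimethyl-2,3-dihydro-4H-chromen-4-one
Product: 17 (2S)-2-[2,5-bis(benzyloxy)-4-methoxyphenyl]-5-hydroxy-7-methoxy-6,8-dimethyl-2,3-dihydro-4H-chromen-4-one
Conditions: TMSCHN2 (1.2 equiv), MeOH/toluene, 0 °C → rt
Reagents that add atoms: (trimethylsilyl)diazomethane, C[Si](C)(C)C=[N+]=[N-]
Why: Diazoalkane O-methylation of the more acidic phenol, in which the free 7-OH (para to C4=O) protonates the reagent and is methylated while the 5-OH, hydrogen-bonded to C4=O, should react far more slowly, and no base is present that could open ring C.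

Step 10
Reactants: 17 (2S)-2-[2,5-bis(benzyloxy)-4-methoxyphenyl]-5-hydroxy-7-methoxy-6,8-dimethyl-2,3-dihydro-4H-chromen-4-one
Product: 18 (2S)-2-(2,5-dihydroxy-4-methoxyphenyl)-5-hydroxy-7-methoxy-6,8-dimethyl-2,3-dihydro-4H-chromen-4-one
Conditions: H2 (1 atm), 10% Pd/C, EtOAc, rt
Reagents that add atoms: none
Why: Catalytic hydrogenolysis of the two benzyl aryl ethers under neutral conditions, in which the cyclic C2–O1 ether and the chelated aryl ketone should survive; the air-sensitive hydroquinone is taken on at once.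

Step 11
Reactants: 18 (2S)-2-(2,5-dihydroxy-4-methoxyphenyl)-5-hydroxy-7-methoxy-6,8-dimethyl-2,3-dihydro-4H-chromen-4-one
Product: 19 2-[(2S)-5-hydroxy-7-methoxy-6,8-dimethyl-4-oxo-3,4-dihydro-2H-chromen-2-yl]-5-methoxycyclohexa-2,5-diene-1,4-dione
Conditions: Ag2O (2 equiv), MgSO4, Et2O, rt, dark
Reagents that add atoms: none
Why: Oxidation of the para-hydroquinone to the quinone by Ag2O under neutral, non-aqueous conditions, which should leave the hydrogen-bonded, fully substituted phenol of ring A and the C2 stereocentre untouched.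

Compound list
1 | 2-methoxybenzene-1,4-diol | COc1cc(O)ccc1O | starting material
2 | 1,4-bis(benzyloxy)-2-methoxybenzene | COc1cc(OCc2ccccc2)ccc1OCc1ccccc1 | intermediate
3 | N-{[2,5-bis(benzyloxy)-4-methoxyphenyl]methylidene}-N-methylmethanaminium dichlorophosphate | COc1cc(OCc2ccccc2)c(C=[N+](C)C)cc1OCc1ccccc1.[O-]P(=O)(Cl)Cl | intermediate (not isolated)
4 | 2,5-bis(benzyloxy)-4-methoxybenzaldehyde | COc1cc(OCc2ccccc2)c(C=O)cc1OCc1ccccc1 | intermediate
5 | tert-butyl[(1-methoxyethenyl)oxy]dimethylsilane | COC(=C)O[Si](C)(C)C(C)(C)C | starting material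
6 | methyl (3S)-3-[2,5-bis(benzyloxy)-4-methoxyphenyl]-3-[(trichlorosilyl)oxy]propanoate | COC(=O)C[C@H](O[Si](Cl)(Cl)Cl)c1cc(OCc2ccccc2)c(OC)cc1OCc1ccccc1 | intermediate (not isolated)
7 | methyl (3S)-3-[2,5-bis(benzyloxy)-4-methoxyphenyl]-3-hydroxypropanoate | COC(=O)C[C@H](O)c1cc(OCc2ccccc2)c(OC)cc1OCc1ccccc1 | intermediate
8 | methyl (3S)-3-[2,5-bis(benzyloxy)-4-methoxyphenyl]-3-[(tert-butyldimethylsilyl)oxy]propanoate | COC(=O)C[C@H](O[Si](C)(C)C(C)(C)C)c1cc(OCc2ccccc2)c(OC)cc1OCc1ccccc1 | intermediate
9 | methyl 2-methyl-3-oxopentanoate | CCC(=O)C(C)C(=O)OC | starting material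
10 | N-methoxy-N-methylacetamide | CON(C)C(C)=O | starting material
11 | methyl 2,4-dimethyl-3,5-dioxohexanoate (epimer and enol mixture) | COC(=O)C(C)C(=O)C(C)C(C)=O | intermediate
12 | methyl (9S)-9-[2,5-bis(benzyloxy)-4-methoxyphenyl]-9-[(tert-butyldimethylsilyl)oxy]-2,4-dimethyl-3,5,7-trioxononanoate (C2/C4 epimers) | COC(=O)C(C)C(=O)C(C)C(=O)CC(=O)C[C@H](O[Si](C)(C)C(C)(C)C)c1cc(OCc2ccccc2)c(OC)cc1OCc1ccccc1 | intermediate
13 | methyl (9S)-9-[2,5-bis(benzyloxy)-4-methoxyphenyl]-9-hydroxy-2,4-dimethyl-3,5,7-trioxononanoate | COC(=O)C(C)C(=O)C(C)C(=O)CC(=O)C[C@H](O)c1cc(OCc2ccccc2)c(OC)cc1OCc1ccccc1 | intermediate (not isolated)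
14 | methyl 4-{(6S)-6-[2,5-bis(benzyloxy)-4-methoxyphenyl]-2-hydroxy-4-oxooxan-2-yl}-2-methyl-3-oxopentanoate | COc1cc(OCc2ccccc2)c(cc1OCc1ccccc1)[C@@H]3CC(=O)CC(O)(O3)C(C)C(=O)C(C)C(=O)OC | intermediate (not isolated)
15 | methyl 4-{(2S)-2-[2,5-bis(benzyloxy)-4-methoxyphenyl]-4-oxo-3,4-dihydro-2H-pyran-6-yl}-2-methyl-3-oxopentanoate (chain epimers) | COc1cc(OCc2ccccc2)c(cc1OCc1ccccc1)[C@@H]3CC(=O)C=C(O3)C(C)C(=O)C(C)C(=O)OC | intermediate
16 | (2S)-2-[2,5-bis(benzyloxy)-4-methoxyphenyl]-5,7-dihydroxy-6,8-dimethyl-2,3-dihydro-4H-chromen-4-one | COc1cc(OCc2ccccc2)c(cc1OCc1ccccc1)[C@@H]3CC(=O)c4c(O)c(C)c(O)c(C)c4O3 | intermediate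
17 | (2S)-2-[2,5-bis(benzyloxy)-4-methoxyphenyl]-5-hydroxy-7-methoxy-6,8-dimethyl-2,3-dihydro-4H-chromen-4-one | COc1cc(OCc2ccccc2)c(cc1OCc1ccccc1)[C@@H]3CC(=O)c4c(O)c(C)c(OC)c(C)c4O3 | intermediate
18 | (2S)-2-(2,5-dihydroxy-4-methoxyphenyl)-5-hydroxy-7-methoxy-6,8-dimethyl-2,3-dihydro-4H-chromen-4-one | COc1cc(O)c(cc1O)[C@@H]2CC(=O)c3c(O)c(C)c(OC)c(C)c3O2 | intermediate
19 | 2-[(2S)-5-hydroxy-7-methoxy-6,8-dimethyl-4-oxo-3,4-dihydro-2H-chromen-2-yl]-5-methoxycyclohexa-2,5-diene-1,4-dione | COC1=CC(=O)C([C@@H]2CC(=O)c3c(O)c(C)c(OC)c(C)c3O2)=CC1=O | target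

Total step count: 11 steps.
Longest linear sequence: 10 steps (steps 1, 2, 3, 4, 6, 7, 8, 9, 10, 11 from compound 1); step 5 is a one-step branch.

The three steps most likely to fail

First, step 8, the key step. Under the alkoxide, ring C may open at O1–C2 by retro-oxa-Michael elimination and close again without stereocontrol. Alternatively, the chelated β-keto ester enolate may be too unreactive, so that C4a is not acylated. The fallback aromatises first and closes ring C last with inversion, and it sets out from aldehyde 4. Steps 3, 4 and 6 are repeated with the (R,R)-catalyst, which should give, through the (R)-trichlorosilyl ether F1, the (R)-hydroxy ester F2, its silyl ether F3 and, with 11, the (R)-triketo ester F4. Mg(OMe)2 in MeOH then effects the Claisen cyclisation on the open chain, the methylene between the two ketones attacking the ester carbon. This gives the acylphloroglucinol silyl ether F5, which has no pyranone to open. HF·pyridine frees the (R)-alcohol F6. Mitsunobu etherification (PPh3, DIAD, THF, 0 °C) by one of the two equivalent ortho phenols closes O1–C2 with inversion and gives the (2S)-chromanone 16, where the fallback rejoins the route.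

Second, step 6. The strongly basic trianion may deprotonate the methylene next to the ester of 8 and expel silanolate faster than the acyl group is transferred, or proton exchange may stall the acylation. The fallback replaces acyl substitution by carbonyl addition and oxidation, and it sets out from ester 8. iBu2AlH (CH2Cl2, −78 °C) gives the (S)-aldehyde F7. The trianion of 11 adds to it at −78 °C to give the hydroxy diketo ester F8. Dess–Martin periodinane oxidises the new carbinol to the ketone, which is compound 12, where the fallback rejoins the route.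

Third, step 7. In the 1,3,5-tricarbonyl array an enol oxygen may close onto a ketone or onto the ester (4-pyranone or 2-pyranone formation) before the alcohol closes the hemiketal. Acid may also ionise the electron-rich benzylic C–O bond or dehydrate the β-hydroxy ketone, with loss of configuration. The fallback closes ring C while only two ketones are present and adds the last propionate unit under near-neutral conditions, and it sets out from ester 8. The dianion of methyl 2-methyl-3-oxobutanoate (LiN(iPr)2, 2 equiv) is acylated by 8 to give the silyloxy diketo ester F9. HF·pyridine then gives the pyranone ester F10, and Me3SnOH (1,2-dichloroethane, 70 °C) hydrolyses its methyl ester to the acid F11. 1,1'-Carbonyldiimidazole gives the acyl imidazole F12, which with MgCl2 and potassium methyl methylmalonate undergoes decarboxylative Claisen condensation to the β-keto ester 15, where the fallback rejoins the route.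

Further compounds
F1 | step 8 | methyl (3R)-3-[2,5-bis(benzyloxy)-4-methoxyphenyl]-3-[(trichlorosilyl)oxy]propanoate | COC(=O)C[C@@H](O[Si](Cl)(Cl)Cl)c1cc(OCc2ccccc2)c(OC)cc1OCc1ccccc1
F2 | step 8 | methyl (3R)-3-[2,5-bis(benzyloxy)-4-methoxyphenyl]-3-hydroxypropanoate | COC(=O)C[C@@H](O)c1cc(OCc2ccccc2)c(OC)cc1OCc1ccccc1
F3 | step 8 | methyl (3R)-3-[2,5-bis(benzyloxy)-4-methoxyphenyl]-3-[(tert-butyldimethylsilyl)oxy]propanoate | COC(=O)C[C@@H](O[Si](C)(C)C(C)(C)C)c1cc(OCc2ccccc2)c(OC)cc1OCc1ccccc1
F4 | step 8 | methyl (9R)-9-[2,5-bis(benzyloxy)-4-methoxyphenyl]-9-[(tert-butyldimethylsilyl)oxy]-2,4-dimethyl-3,5,7-trioxononanoate | COC(=O)C(C)C(=O)C(C)C(=O)CC(=O)C[C@@H](O[Si](C)(C)C(C)(C)C)c1cc(OCc2ccccc2)c(OC)cc1OCc1ccccc1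
F5 | step 8 | (3R)-3-[2,5-bis(benzyloxy)-4-methoxyphenyl]-3-[(tert-butyldimethylsilyl)oxy]-1-(2,4,6-trihydroxy-3,5-dimethylphenyl)propan-1-one | Cc1c(O)c(C)c(O)c(C(=O)C[C@@H](O[Si](C)(C)C(C)(C)C)c2cc(OCc3ccccc3)c(OC)cc2OCc2ccccc2)c1O
F6 | step 8 | (3R)-3-[2,5-bis(benzyloxy)-4-methoxyphenyl]-3-hydroxy-1-(2,4,6-trihydroxy-3,5-dimethylphenyl)propan-1-one | Cc1c(O)c(C)c(O)c(C(=O)C[C@@H](O)c2cc(OCc3ccccc3)c(OC)cc2OCc2ccccc2)c1O
F7 | step 6 | (3S)-3-[2,5-bis(benzyloxy)-4-methoxyphenyl]-3-[(tert-butyldimethylsilyl)oxy]propanal | O=CC[C@H](O[Si](C)(C)C(C)(C)C)c1cc(OCc2ccccc2)c(OC)cc1OCc1ccccc1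
F8 | step 6 | methyl (9S)-9-[2,5-bis(benzyloxy)-4-methoxyphenyl]-9-[(tert-butyldimethylsilyl)oxy]-7-hydroxy-2,4-dimethyl-3,5-dioxononanoate | COC(=O)C(C)C(=O)C(C)C(=O)CC(O)C[C@H](O[Si](C)(C)C(C)(C)C)c1cc(OCc2ccccc2)c(OC)cc1OCc1ccccc1
F9 | step 7 | methyl (7S)-7-[2,5-bis(benzyloxy)-4-methoxyphenyl]-7-[(tert-butyldimethylsilyl)oxy]-2-methyl-3,5-dioxoheptanoate | COC(=O)C(C)C(=O)CC(=O)C[C@H](O[Si](C)(C)C(C)(C)C)c1cc(OCc2ccccc2)c(OC)cc1OCc1ccccc1
F10 | step 7 | methyl 2-{(2S)-2-[2,5-bis(benzyloxy)-4-methoxyphenyl]-4-oxo-3,4-dihydro-2H-pyran-6-yl}propanoate | COc1cc(OCc2ccccc2)c(cc1OCc1ccccc1)[C@@H]3CC(=O)C=C(O3)C(C)C(=O)OC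
F11 | step 7 | 2-{(2S)-2-[2,5-bis(benzyloxy)-4-methoxyphenyl]-4-oxo-3,4-dihydro-2H-pyran-6-yl}propanoic acid | COc1cc(OCc2ccccc2)c(cc1OCc1ccccc1)[C@@H]3CC(=O)C=C(O3)C(C)C(O)=O
F12 | step 7 | 2-{(2S)-2-[2,5-bis(benzyloxy)-4-methoxyphenyl]-4-oxo-3,4-dihydro-2H-pyran-6-yl}-1-(1H-imidazol-1-yl)propan-1-one | COc1cc(OCc2ccccc2)c(cc1OCc1ccccc1)[C@@H]3CC(=O)C=C(O3)C(C)C(=O)n1ccnc1
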